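**Strategy.** Everything rests on cutting ring C at C2–C3. In the flavanone, C2 carries O1 and ring B; in an O1-benzyl ether of ring A this carbon is a CH2 whose two enantiotopic C–H bonds are activated twice (α to O1, benzylic to the 4'-oxygenated ring B) and sit 1,6 to the carbene carbon of an ortho diazoacetyl group, the future C3. A chiral dirhodium carboxylate makes that carbene, which inserts into one of these bonds, closing ring C and setting C2 in one operation. The precursor is a 2-benzyloxy-4,6-bis(silyloxy)phenyl diazomethyl ketone whose benzyl group is the complete prenylated ring B; all four phenols are silyl ethers, so one buffered fluoride step finishes the synthesis.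

Key step: step 7

Remarks on the chemistry (assumptions):
- The sense of induction of Rh2(PTTL)4 (dirhodium tetrakis[N-phthaloyl-tert-leucinate], a divalent rhodium carboxylate) with this acceptor-only carbene cannot be assigned with certainty in advance. The catalyst enantiomer delivering (2S) is chosen by a trial run.
- 3-Bromo-4,5-dihydroxybenzaldehyde and tributyl(3-methylbut-2-en-1-yl)stannane are taken as catalogue compounds.
- TBS = tert-butyldimethylsilyl, TIPS = triisopropylsilyl, prenyl = 3-methylbut-2-en-1-yl. Silyl ethers are used on ring B as well as ring A, so that no acetal C–H bond or basic acetal oxygen is present in the carbene step and no acid is needed next to the ortho-prenylphenol at the end.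

**Route**

Step 1
Reactants: 1 3-bromo-4,5-dihydroxybenzaldehyde
Product: 2 3-bromo-4,5-bis(tert-butyldimethylsilyloxy)benzaldehyde
Conditions: TBSCl (2.5 equiv), imidazole, DMF, rt
Reagents that add atoms: tert-butyldimethylsilyl chloride, CC(C)(C)[Si](C)(C)Cl
Why: Imidazole-promoted O-silylation should convert both catechol hydroxyls into TBS ethers, which mask the acidic phenols for the coupling and Mitsunobu steps and leave the aldehyde and the aryl bromide untouched.

Step 2
Reactants: 2 3-bromo-4,5-bis(tert-butyldimethylsilyloxy)benzaldehyde; 3 tributyl(3-methylbut-2-en-1-yl)stannane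
Product: 4 3,4-bis(tert-butyldimethylsilyloxy)-5-(3-methylbut-2-en-1-yl)benzaldehyde
Conditions: Pd(PPh3)4 (5 mol %), DMF, 100 °C
Reagents that add atoms: none
Why: Stille cross-coupling, in which zerovalent palladium inserts into the C–Br bond, the prenyl group is delivered from tin, and the aryl(η3-prenyl)palladium intermediate should reductively eliminate at its unsubstituted CH2 terminus to give the linear prenyl arene under neutral conditions that spare the aldehyde and the aryl silyl ethers.

Step 3
Reactants: 4 3,4-bis(tert-butyldimethylsilyloxy)-5-(3-methylbut-2-en-1-yl)benzaldehyde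
Product: 5 [3,4-bis(tert-butyldimethylsilyloxy)-5-(3-methylbut-2-en-1-yl)phenyl]methanol
Conditions: NaBH4, THF/MeOH, 0 °C; then H2O
Reagents that add atoms: none
Why: Borohydride reduction of the aldehyde to the primary benzylic alcohol is chemoselective at 0 °C, the trisubstituted alkene and the aryl silyl ethers being unaffected by brief exposure.

Step 4
Reactants: 6 2',4',6'-trihydroxyacetophenone
Product: 7 1-[2-hydroxy-4,6-bis(triisopropylsilyloxy)phenyl]ethan-1-one
Conditions: TIPSCl (2.2 equiv), imidazole, DMF, 0 °C to rt
Reagents that add atoms: triisopropylsilyl chloride, CC(C)[Si](Cl)(C(C)C)C(C)C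
Why: Regioselective silylation, in which the para hydroxyl and one ortho hydroxyl react with the bulky silyl chloride while the last ortho hydroxyl stays locked in its hydrogen bond to the acetyl oxygen and is left free as the future O1.

Step 5
Reactants: 7 1-[2-hydroxy-4,6-bis(triisopropylsilyloxy)phenyl]ethan-1-one; 5 [3,4-bis(tert-butyldimethylsilyloxy)-5-(3-methylbut-2-en-1-yl)phenyl]methanol
Product: 8 1-[2-{[3,4-bis(tert-butyldimethylsilyloxy)-5-(3-methylbut-2-en-1-yl)phenyl]methoxy}-4,6-bis(triisopropylsilyloxy)phenyl]ethan-1-one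
Conditions: PPh3, DIAD, THF, 0 °C to rt
Reagents that add atoms: none
Why: Mitsunobu etherification, in which the hydrogen-bonded phenol is acidic enough to protonate the PPh3/DIAD betaine and its phenoxide displaces the activated primary benzylic oxyphosphonium, forming the O1–CH2 bond under neutral conditions that no silyl ether is exposed to base or fluoride.

Step 6
Reactants: 8 1-[2-{[3,4-bis(tert-butyldimethylsilyloxy)-5-(3-methylbut-2-en-1-yl)phenyl]methoxy}-4,6-bis(triisopropylsilyloxy)phenyl]ethan-1-one
Product: 10 1-[2-{[3,4-bis(tert-butyldimethylsilyloxy)-5-(3-methylbut-2-en-1-yl)phenyl]methoxy}-4,6-bis(triisopropylsilyloxy)phenyl]-2-diazoethan-1-one, via trifluoroacetyl ketone 9 (not isolated)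
Conditions: LiN(SiMe3)2, THF, −78 °C; CF3CO2CH2CF3; cold dilute HCl work-up; then 4-AcNHC6H4SO2N3, Et3N, H2O (1 equiv), MeCN, rt
Reagents that add atoms: 2,2,2-trifluoroethyl trifluoroacetate, O=C(OCC(F)(F)F)C(F)(F)F (trifluoroacetyl group of 9 only); 4-acetamidobenzenesulfonyl azide, CC(=O)Nc1ccc(cc1)S(=O)(=O)N=[N+]=[N-] (the two diazo nitrogens of 10)
Why: Detrifluoroacetylative (Regitz-type) diazo transfer, in which kinetic enolisation at the methyl group (the only enolisable position) and Claisen trifluoroacetylation give 1,3-diketone 9, whose enolate accepts the diazo group from the sulfonyl azide and expels the trifluoroacetyl group as the N-sulfonyl trifluoroacetamide, the bulky TIPS group on the neighbouring oxygen being too slow to migrate to the enolate at −78 °C.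

Step 7
Reactants: 10 1-[2-{[3,4-bis(tert-butyldimethylsilyloxy)-5-(3-methylbut-2-en-1-yl)phenyl]methoxy}-4,6-bis(triisopropylsilyloxy)phenyl]-2-diazoethan-1-one
Product: 11 (2S)-2-[3,4-bis(tert-butyldimethylsilyloxy)-5-(3-methylbut-2-en-1-yl)phenyl]-5,7-bis(triisopropylsilyloxy)chroman-4-one
Conditions: Rh2(PTTL)4 (1 mol %, the enantiomer that gives the (2S)-ketone), toluene, 0 °C, slow addition of 10
Reagents that add atoms: none
Why: The dirhodium carboxylate displaces N2 from 10 to give an electrophilic rhodium carbene at the future C3, which takes one of the two benzylic C–H bonds of the O1–CH2–aryl group through a concerted three-centre transition state with hydride-transfer character, forming the C2–C3 and C3–H bonds together (intramolecular carbene C–H insertion). The closest known reaction type is the closure of chroman-4-ones from ortho-alkoxyaryl diazomethyl ketones with chiral dirhodium carboxylates. Ring C closes as a six-membered ring by 1,6-insertion, the only insertion mode open to the carbene because the 1,5-position is the ether oxygen itself. The C2 stereocentre is set by the catalyst alone: the phthalimido wall of the tert-leucinate ligands selects between the enantiotopic C2–H bonds, with the ligand hand for (2S) chosen as remarked before the steps. The step needs insertion to outrun attack of O1 on the carbene (oxonium ylide, then benzyl 1,2-shift to a benzofuranone); this is secured by the double activation of the C2–H bonds (α to O1 and benzylic to the 4'-silyloxy ring B), by the low basicity of an aryl ether oxygen conjugated to the acyl group, and by a bulky carboxylate catalyst in a non-polar solvent. Silyl ethers leave no acetal C–H bond or basic acetal oxygen to compete, the TIPS group shields O5, and slow addition keeps the carbene from dimerising or cyclopropanating the prenyl alkene of a second molecule.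

Step 8
Reactants: 11 (2S)-2-[3,4-bis(tert-butyldimethylsilyloxy)-5-(3-methylbut-2-en-1-yl)phenyl]-5,7-bis(triisopropylsilyloxy)chroman-4-one
Product: 12 sigmoidin B [(2S)-2-[3,4-dihydroxy-5-(3-methylbut-2-en-1-yl)phenyl]-5,7-dihydroxychroman-4-one]
Conditions: Bu4NF/AcOH (1:1, 6 equiv), THF, 0 °C to rt
Reagents that add atoms: none
Why: Fluoride cleaves all four aryl O–Si bonds in one operation (global desilylation), and the acetic acid buffer keeps each liberated phenol protonated, so that neither base-induced opening of ring C to the chalcone (which would racemise C2) nor acid-induced cyclisation of the prenyl group onto the 4'-hydroxyl should occur.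

**Compound list**

1 | 3-bromo-4,5-dihydroxybenzaldehyde | O=Cc1cc(O)c(O)c(Br)c1 | starting material
2 | 3-bromo-4,5-bis(tert-butyldimethylsilyloxy)benzaldehyde | O=Cc1cc(O[Si](C)(C)C(C)(C)C)c(O[Si](C)(C)C(C)(C)C)c(Br)c1 | intermediate
3 | tributyl(3-methylbut-2-en-1-yl)stannane | CCCC[Sn](CCCC)(CCCC)CC=C(C)C | starting material
4 | 3,4-bis(tert-butyldimethylsilyloxy)-5-(3-methylbut-2-en-1-yl)benzaldehyde | CC(C)=CCc1cc(C=O)cc(O[Si](C)(C)C(C)(C)C)c1O[Si](C)(C)C(C)(C)C | intermediate
5 | [3,4-bis(tert-butyldimethylsilyloxy)-5-(3-methylbut-2-en-1-yl)phenyl]methanol | CC(C)=CCc1cc(CO)cc(O[Si](C)(C)C(C)(C)C)c1O[Si](C)(C)C(C)(C)C | intermediate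
6 | 2',4',6'-trihydroxyacetophenone | CC(=O)c1c(O)cc(O)cc1O | starting material
7 | 1-[2-hydroxy-4,6-bis(triisopropylsilyloxy)phenyl]ethan-1-one | CC(=O)c1c(O)cc(O[Si](C(C)C)(C(C)C)C(C)C)cc1O[Si](C(C)C)(C(C)C)C(C)C | intermediate
8 | 1-[2-{[3,4-bis(tert-butyldimethylsilyloxy)-5-(3-methylbut-2-en-1-yl)phenyl]methoxy}-4,6-bis(triisopropylsilyloxy)phenyl]ethan-1-one | CC(C)=CCc1cc(COc2cc(O[Si](C(C)C)(C(C)C)C(C)C)cc(O[Si](C(C)C)(C(C)C)C(C)C)c2C(C)=O)cc(O[Si](C)(C)C(C)(C)C)c1O[Si](C)(C)C(C)(C)C | intermediate
9 | 1-[2-{[3,4-bis(tert-butyldimethylsilyloxy)-5-(3-methylbut-2-en-1-yl)phenyl]methoxy}-4,6-bis(triisopropylsilyloxy)phenyl]-4,4,4-trifluorobutane-1,3-dione | CC(C)=CCc1cc(COc2cc(O[Si](C(C)C)(C(C)C)C(C)C)cc(O[Si](C(C)C)(C(C)C)C(C)C)c2C(=O)CC(=O)C(F)(F)F)cc(O[Si](C)(C)C(C)(C)C)c1O[Si](C)(C)C(C)(C)C | intermediate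
10 | 1-[2-{[3,4-bis(tert-butyldimethylsilyloxy)-5-(3-methylbut-2-en-1-yl)phenyl]methoxy}-4,6-bis(triisopropylsilyloxy)phenyl]-2-diazoethan-1-one | CC(C)=CCc1cc(COc2cc(O[Si](C(C)C)(C(C)C)C(C)C)cc(O[Si](C(C)C)(C(C)C)C(C)C)c2C(=O)C=[N+]=[N-])cc(O[Si](C)(C)C(C)(C)C)c1O[Si](C)(C)C(C)(C)C | intermediate
11 | (2S)-2-[3,4-bis(tert-butyldimethylsilyloxy)-5-(3-methylbut-2-en-1-yl)phenyl]-5,7-bis(triisopropylsilyloxy)chroman-4-one | CC(C)=CCc1cc([C@@H]2CC(=O)c3c(O[Si](C(C)C)(C(C)C)C(C)C)cc(O[Si](C(C)C)(C(C)C)C(C)C)cc3O2)cc(O[Si](C)(C)C(C)(C)C)c1O[Si](C)(C)C(C)(C)C | intermediate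
12 | sigmoidin B, (2S)-2-[3,4-dihydroxy-5-(3-methylbut-2-en-1-yl)phenyl]-5,7-dihydroxychroman-4-one | CC(C)=CCc1cc([C@@H]2CC(=O)c3c(O)cc(O)cc3O2)cc(O)c1O | target

**Step count and risk**

Total steps: 8. Longest linear sequence: 7 steps (steps 1, 2, 3, 5, 6, 7, 8 from compound 1); the ring A branch (step 4) joins at step 5.

Steps most likely to fail:

1. Step 7 (carbene C–H insertion). The carbene may be captured by the lone pair of O1, giving an ylide that undergoes a benzyl 1,2-shift, faster than it inserts. Alternatively, the ligand sphere may discriminate poorly between the two enantiotopic C2–H bonds of an acceptor-only carbene. The fallback avoids the carbene altogether; it sets out from aldehyde 4 and acetophenone 7 and comes back at 11. A Claisen–Schmidt condensation mediated by LiN(SiMe3)2 (THF, −78 °C to rt), which avoids hydroxide and so spares the silyl ethers, should give the (E)-2'-hydroxychalcone F1. NaOAc in warm ethanol should then close ring C by oxa-Michael addition to the racemic flavanone F2. A kinetic resolution by asymmetric transfer hydrogenation (RuCl[(R,R)-TsDPEN](p-cymene), HCO2H/Et3N) should, by the usual facial preference of this catalyst for aryl ketones, reduce the (2R)-ketone to the cis-(2R,4R)-flavan-4-ol F3. The unreacted (2S)-ketone 11 is then separated by chromatography; the catalyst enantiomer is confirmed on a small sample first.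

2. Step 5 (Mitsunobu etherification). Alkylation of the hydrogen-bonded, ortho-acylated phenol may stall at the betaine stage, or the electron-rich benzylic oxyphosphonium may ionise and alkylate ring A at carbon. The fallback sets out from alcohol 5 and comes back at 8. An Appel reaction (CBr4, PPh3, CH2Cl2, 0 °C) should give the benzylic bromide F4, which is used at once to alkylate phenol 7 with Ag2O in toluene in the dark. This Williamson-type etherification through the silver phenoxide involves no soluble base that could attack the aryl silyl ethers.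

3. Step 2 (Stille prenylation). Reductive elimination may take place at the dimethyl-substituted terminus of the prenyl–palladium intermediate, giving the reverse-prenyl (1,1-dimethylallyl) isomer. The fallback sets out from bromide 2 and comes back at 4. Stille coupling with allyltributylstannane (Pd(PPh3)4, DMF, 100 °C), where the symmetrical allyl group raises no regiochemical question, should give the allyl aldehyde F5. Olefin cross-metathesis with excess 2-methylbut-2-ene (second-generation Grubbs catalyst RuCl2(=CHPh)(PCy3)(H2IMes), CH2Cl2, 40 °C) should then convert the allyl into the prenyl group.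

**Further compounds**

F1 | step 7 | (E)-3-[3,4-bis(tert-butyldimethylsilyloxy)-5-(3-methylbut-2-en-1-yl)phenyl]-1-[2-hydroxy-4,6-bis(triisopropylsilyloxy)phenyl]prop-2-en-1-one | CC(C)=CCc1cc(/C=C/C(=O)c2c(O)cc(O[Si](C(C)C)(C(C)C)C(C)C)cc2O[Si](C(C)C)(C(C)C)C(C)C)cc(O[Si](C)(C)C(C)(C)C)c1O[Si](C)(C)C(C)(C)C
F2 | step 7 | racemic 2-[3,4-bis(tert-butyldimethylsilyloxy)-5-(3-methylbut-2-en-1-yl)phenyl]-5,7-bis(triisopropylsilyloxy)chroman-4-one | CC(C)=CCc1cc(C2CC(=O)c3c(O[Si](C(C)C)(C(C)C)C(C)C)cc(O[Si](C(C)C)(C(C)C)C(C)C)cc3O2)cc(O[Si](C)(C)C(C)(C)C)c1O[Si](C)(C)C(C)(C)C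
F3 | step 7 | (2R,4R)-2-[3,4-bis(tert-butyldimethylsilyloxy)-5-(3-methylbut-2-en-1-yl)phenyl]-5,7-bis(triisopropylsilyloxy)chroman-4-ol | CC(C)=CCc1cc([C@H]2C[C@@H](O)c3c(O[Si](C(C)C)(C(C)C)C(C)C)cc(O[Si](C(C)C)(C(C)C)C(C)C)cc3O2)cc(O[Si](C)(C)C(C)(C)C)c1O[Si](C)(C)C(C)(C)C
F4 | step 5 | 5-(bromomethyl)-1,2-bis(tert-butyldimethylsilyloxy)-3-(3-methylbut-2-en-1-yl)benzene | CC(C)=CCc1cc(CBr)cc(O[Si](C)(C)C(C)(C)C)c1O[Si](C)(C)C(C)(C)C
F5 | step 2 | 3,4-bis(tert-butyldimethylsilyloxy)-5-(prop-2-en-1-yl)benzaldehyde | C=CCc1cc(C=O)cc(O[Si](C)(C)C(C)(C)C)c1O[Si](C)(C)C(C)(C)C
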